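**Retrosynthetic overview**

1. Last disconnection C12–C13: Stille coupling of a 4-stannylbutenolide with the (E)-C11=C12 iodoalkene on C9 of the finished trans-decalin (rings A and B).
2. Ring A is opened at C3=C4: ring-closing carbonyl–olefin metathesis between the C4 methyl ketone on C5 and a C3=C(CH3)2 arm on C10 of a fully oxygenated ring B cyclohexane, with acetone as the only co-product.
3. Feature that makes this possible: in ring B the quaternary C5 carries the C4 acetyl carbon and the neighbouring C10 carries the C1–C2–C3 arm, trans and both equatorial, so a ketone with no α-hydrogen on the ring side faces an electron-rich olefin at six-ring distance; because the ketone itself is the metathesis partner, no isolated C=C is present when the C7=C8 enone is osmylated.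
4. Ring B comes from an enantioselective Diels–Alder reaction of an (E)-2-methyl-2-enal (C9, C10, C11, C20 and the C1–C3 arm) with a 2-silyloxypenta-1,3-diene (C5–C8, C17), which sets C9 and C10; C5 follows by enolate methylation and aldol addition, C7/C8 by osmylation, C6 by hydride reduction.
5. Order of ring formation: ring B (Diels–Alder), then ring A (metathesis at C3=C4), then attachment of the preformed butenolide ring.

Key step: step 17

Remark on notation: clerodane numbering of the target (C1–C20) is used for every intermediate; β is the face of ring B that carries the methyl groups C17, C19 and C20 in the target, α the opposite face.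

Assumption: the (R)-configured oxazaborolidinium catalyst of step 3 is taken to expose the enal face that leads to the C9/C10 configuration drawn (formyl C–H···O binding model for 2-substituted enals); should the first adduct prove to be the antipode, the mirror-image catalyst is used.

**Route**

Step 1
Reactants: 1 4-[(tert-butyldimethylsilyl)oxy]butanal; 2 2-(triphenylphosphoranylidene)propanal
Product: 3 (E)-6-[(tert-butyldimethylsilyl)oxy]-2-methylhex-2-enal
Conditions: toluene, 90 °C
Reagents that add atoms: none
Why: Wittig olefination with a formyl-stabilised ylide is (E)-selective, so the formyl carbon (C11) ends trans to the C1 chain across the new C9=C10 bond, which later becomes the trans C11/C1 relationship of ring B.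

Step 2
Reactants: 4 (E)-pent-3-en-2-one
Product: 5 (E)-triisopropyl(penta-1,3-dien-2-yloxy)silane
Conditions: TIPSOTf, Et3N, Et2O, 0 °C → rt
Reagents that add atoms: triisopropylsilyl trifluoromethanesulfonate, CC(C)[Si](C(C)C)(C(C)C)OS(=O)(=O)C(F)(F)F
Why: Soft enolisation (silyl triflate and amine) removes a proton from the α′-methyl group and traps the cross-conjugated enolate as the 2-silyloxy-1,3-diene without touching the (E)-propenyl unit (silyl enol ether formation).

Step 3
Reactants: 3 (E)-6-[(tert-butyldimethylsilyl)oxy]-2-methylhex-2-enal; 5 (E)-triisopropyl(penta-1,3-dien-2-yloxy)silane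
Product: 6 6-[3-(tert-butyldimethylsilyloxy)propyl]-1,2-dimethyl-4-(triisopropylsilyloxy)cyclohex-3-ene-1-carbaldehyde (ring B; 9α-formyl; 9β-methyl; 10β-arm; both C8 epimers)
Conditions: (R)-B-(o-tolyl)oxazaborolidine of α,α-diphenylprolinol·HNTf2 (20 mol%), CH2Cl2, −78 → −40 °C
Reagents that add atoms: none
Why: Catalytic enantioselective Diels–Alder reaction: the chiral oxazaborolidinium Lewis acid binds the formyl group and shields one enal face, the 2-silyloxy group directs its CH2 terminus (C5) to the β-carbon C10 and the terminal methyl directs C8 to C9, suprafacial addition to the (E)-enal fixes the C20 methyl cis and the formyl group trans to the C10 arm, and the catalyst fixes the absolute sense at C9 and C10, while C8 forms without control and is erased in step 6.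

Step 4
Reactants: 6 ring B aldehyde (Diels–Alder adduct)
Product: 7 [6-[3-(tert-butyldimethylsilyloxy)propyl]-1,2-dimethyl-4-(triisopropylsilyloxy)cyclohex-3-en-1-yl]methanol (C11 primary alcohol)
Conditions: NaBH4, MeOH, 0 °C
Reagents that add atoms: none
Why: Borohydride reduction of the neopentyl aldehyde to the primary alcohol while the ring carbonyl stays masked as the silyl enol ether; no stereocentre is affected.

Step 5
Reactants: 7 C11 primary alcohol
Product: 8 bis-TBS ether of 7 (C3–OTBS and C11–OTBS; C6 triisopropylsilyl enol ether)
Conditions: TBSCl, imidazole, DMF, rt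
Reagents that add atoms: tert-butyldimethylsilyl chloride, CC(C)(C)[Si](C)(C)Cl
Why: Standard silylation of the primary alcohol so that C11 survives the enolate chemistry as a silyl ether.

Step 6
Reactants: 8 bis-TBS silyl enol ether
Product: 9 5-[3-(tert-butyldimethylsilyloxy)propyl]-4-[(tert-butyldimethylsilyloxy)methyl]-3,4-dimethylcyclohex-2-en-1-one (C6 ketone; C7=C8; 9β-methyl; 10β-arm)
Conditions: Pd(OAc)2 (1.1 equiv), MeCN, 40 °C
Reagents that add atoms: none
Why: Saegusa–Ito oxidation: the silyl enol ether gives a C7-bound palladium enolate whose only β-hydrogen is on C8, so β-hydride elimination delivers the C7=C8 enone regiospecifically and removes the uncontrolled C8 centre.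

Step 7
Reactants: 9 ring B enone
Product: 11 5α-methyl enone (C19 methyl in place), via lithium dienolate 10 (not isolated)
Conditions: LiN(i-Pr)2, THF, −78 °C; MeI, DMPU, −78 → −30 °C
Reagents that add atoms: iodomethane, CI
Why: Kinetic deprotonation of the enone at the α′-carbon C5 gives the cross-conjugated dienolate 10, which is C-methylated (enolate alkylation, methyl expected anti to the C10 arm); the C5 configuration is not needed because the centre is planarised again in step 8.

Step 8
Reactants: 11 5α-methyl enone
Product: 13 5α-(1-hydroxyethyl)-5β-methyl enone (carbinol epimers), via lithium dienolate 12 (not isolated)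
Conditions: LiN(i-Pr)2, THF, −78 °C; CH3CHO, −78 °C; AcOH quench at −78 °C
Reagents that add atoms: acetaldehyde, CC=O
Why: Aldol addition of the tetrasubstituted dienolate 12 to acetaldehyde builds the C5 quaternary centre, the aldehyde entering anti to the neighbouring C10 arm and away from the pseudoaxial C20 methyl (usual 2,3-trans outcome), so that C4 is α and the C19 methyl β; the carbinol configuration is irrelevant.

Step 9
Reactants: 13 aldol adduct
Product: 14 5α-acetyl-5β-methyl enone (2,2-disubstituted 1,3-diketone; C4 ketone in place)
Conditions: Dess–Martin periodinane, CH2Cl2, rt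
Reagents that add atoms: none
Why: Dess–Martin oxidation converts the secondary alcohol into the C4 methyl ketone under neutral conditions that do not cleave the resulting non-enolisable 1,3-diketone (no retro-Claisen, no retro-aldol).

Step 10
Reactants: 14 enone diketone
Product: 15 7α,8α-dihydroxy diketone (8β-methyl)
Conditions: OsO4 (5 mol%), N-methylmorpholine N-oxide, citric acid, t-BuOH–H2O, rt
Reagents that add atoms: osmium tetroxide, O=[Os](=O)(=O)=O; N-methylmorpholine N-oxide (reoxidant, ultimate oxygen source), C[N+]1([O-])CCOCC1; water, O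
Why: Catalytic osmium tetroxide cis-dihydroxylation of the only C=C in the molecule; the reagent approaches the α face because the β face of C7=C8 is covered by the pseudoaxial C19 and C20 methyl groups, giving both new C–O bonds α (C8 methyl β).

Step 11
Reactants: 15 dihydroxy diketone
Product: 16 6β,7α,8α-triol with intact C4 methyl ketone
Conditions: NaBH4, MeOH–CH2Cl2, −78 → −40 °C
Reagents that add atoms: none
Why: Borohydride reduction is chemoselective for the α-hydroxy ring ketone (inductively activated, hydride delivered from the alkoxyborohydride of the α-face hydroxyls) over the neopentyl methyl ketone, and axial attack from the α face (the β face is blocked by the axial C19 methyl on C5) gives the equatorial 6β-alcohol.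

Step 12
Reactants: 16 triol
Product: 17 6β,7α-diacetate (8α-hydroxyl free; bis-TBS ether)
Conditions: Ac2O, pyridine, DMAP (cat.), CH2Cl2, 0 °C → rt
Reagents that add atoms: acetic anhydride, CC(=O)OC(C)=O
Why: Acetylation (nucleophilic catalysis by DMAP) esterifies the two secondary alcohols and leaves the hindered tertiary 8-hydroxyl free, installing the acetates of the target, which also protect C6 and C7 during the later oxidation.

Step 13
Reactants: 17 diacetate bis-TBS ether
Product: 18 diacetate with free C3 and C11 primary alcohols
Conditions: HF·pyridine, THF–pyridine, 0 °C → rt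
Reagents that add atoms: none
Why: Fluoride-induced desilylation frees both primary alcohols in one operation; acetates, ketone and tertiary alcohol are inert to buffered hydrogen fluoride.

Step 14
Reactants: 18 diacetate diol
Product: 19 diacetate dialdehyde (C3 and C11 formyl groups)
Conditions: Dess–Martin periodinane, CH2Cl2, 0 °C → rt
Reagents that add atoms: none
Why: Dess–Martin oxidation of both primary alcohols to aldehydes (the tertiary alcohol cannot be oxidised), giving the C3 and C11 formyl groups at neutral pH.

Step 15
Reactants: 19 diacetate dialdehyde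
Product: 20 C11 aldehyde with a C3=C(CH3)2 arm on C10
Conditions: i-PrPPh3I, n-BuLi, THF, 0 °C; then 19, −78 → −20 °C
Reagents that add atoms: isopropyltriphenylphosphonium iodide, CC(C)[P+](c1ccccc1)(c1ccccc1)c1ccccc1.[I-]
Why: Wittig olefination with a bulky non-stabilised ylide at low temperature is selective for the unhindered C3 aldehyde; the neopentyl C11 aldehyde (on quaternary C9) and the C4 ketone (on quaternary C5) react far more slowly.

Step 16
Reactants: 20 C11 aldehyde
Product: 21 (E)-C11=C12 iodoalkene carrying the C4 acetyl group and the C3=C(CH3)2 arm (metathesis precursor)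
Conditions: CrCl2, CHI3, THF, 0 °C → rt
Reagents that add atoms: iodoform, IC(I)I
Why: Takai olefination: the geminal dichromium reagent from iodoform and CrCl2 (divalent chromium) adds to aldehydes but not to ketones or esters and gives the (E)-iodoalkene with high selectivity.

Step 17
Reactants: 21 keto olefin
Product: 23 6β,7α-diacetoxy-8α-hydroxy-9α-[(E)-2-iodovinyl] trans-decalin with the C3=C4 bond (rings A and B), via oxetane 22 (not isolated)
Conditions: FeCl3 (20 mol%), ClCH2CH2Cl, rt
Reagents that add atoms: none
Why: FeCl3 binds the C4 ketone and the electron-rich C3=C(CH3)2 olefin adds to it in an asynchronous concerted [2+2] cycloaddition to give the oxetane 22, which the same Lewis acid opens in the opposite sense (retro-[2+2]) so that volatile acetone leaves and the C3=C4 bond remains. The closest known reaction is the iron trichloride-catalysed ring-closing carbonyl–olefin metathesis of α,α-disubstituted ketones carrying a prenyl arm, aliphatic methyl ketones included, for which a chloride-bridged dimer of trivalent iron is taken as the active superelectrophile. Ring A closes in the 6-exo mode (C3 attacks C4, the isopropylidene carbon stays outside the ring) through a chair-like transition state that spans the trans-diequatorial C5–C4 and C10–C1 bonds, hence the trans-decalin; the four-membered oxetane ring is only transient. No stereocentre of the product is created (C3 and C4 become sp2, the two oxetane centres are erased), and the centres set earlier are not at risk because C5 and C9 are quaternary. The step needs chemoselectivity for the ketone over the two acetate carbonyls, the iodoalkene and the tertiary alcohol, and metathesis instead of carbonyl-ene or Prins diversion: the ketone is the only carbonyl electrophilic enough, it has no α-hydrogen on the ring side, the iodoalkene is electron-poor, and loss of acetone makes the fragmentation irreversible.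

Step 18
Reactants: 24 4-bromofuran-2(5H)-one
Product: 25 4-(tributylstannyl)furan-2(5H)-one
Conditions: (Bu3Sn)2, Pd(PPh3)4 (5 mol%), toluene, 100 °C
Reagents that add atoms: hexabutylditin, CCCC[Sn](CCCC)(CCCC)[Sn](CCCC)(CCCC)CCCC
Why: Palladium-catalysed stannylation of a vinyl bromide with a distannane (oxidative addition to zerovalent palladium, tin–palladium exchange, reductive elimination).

Step 19
Reactants: 23 iodovinyl trans-decalin; 25 4-(tributylstannyl)furan-2(5H)-one
Product: 26 CNP0383656.1 (6β,7α-diacetoxy-8α-hydroxy-trans-cleroda-3,11E,13-trien-15,16-olide)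
Conditions: Pd2(dba)3 (5 mol%), AsPh3 (20 mol%), NMP, 45 °C
Reagents that add atoms: none
Why: Stille cross-coupling joins C12 and C13 with retention of the (E)-alkene geometry under neutral conditions that the acetates, the tertiary alcohol and the butenolide tolerate.

**Compound list**

1 | 4-[(tert-butyldimethylsilyl)oxy]butanal | O=CCCCO[Si](C)(C)C(C)(C)C | starting material
2 | 2-(triphenylphosphoranylidene)propanal | CC(C=O)=P(c1ccccc1)(c1ccccc1)c1ccccc1 | starting material
3 | (E)-6-[(tert-butyldimethylsilyl)oxy]-2-methylhex-2-enal | O=C/C(C)=C/CCCO[Si](C)(C)C(C)(C)C | intermediate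
4 | (E)-pent-3-en-2-one | C/C=C/C(C)=O | starting material
5 | (E)-triisopropyl(penta-1,3-dien-2-yloxy)silane | C=C(O[Si](C(C)C)(C(C)C)C(C)C)/C=C/C | intermediate
6 | 6-[3-(tert-butyldimethylsilyloxy)propyl]-1,2-dimethyl-4-(triisopropylsilyloxy)cyclohex-3-ene-1-carbaldehyde; 9α-formyl, 9β-methyl, 10β-arm, C8 epimers | CC(C)[Si](C(C)C)(C(C)C)OC1=CC(C)[C@](C)(C=O)[C@@H](CCCO[Si](C)(C)C(C)(C)C)C1 | intermediate
7 | C11 primary alcohol from 6 (9α-hydroxymethyl) | CC(C)[Si](C(C)C)(C(C)C)OC1=CC(C)[C@](C)(CO)[C@@H](CCCO[Si](C)(C)C(C)(C)C)C1 | intermediate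
8 | bis-TBS ether of 7 (C6 triisopropylsilyl enol ether) | CC(C)[Si](C(C)C)(C(C)C)OC1=CC(C)[C@](C)(CO[Si](C)(C)C(C)(C)C)[C@@H](CCCO[Si](C)(C)C(C)(C)C)C1 | intermediate
9 | ring B enone: 5-[3-(TBS-oxy)propyl]-4-[(TBS-oxy)methyl]-3,4-dimethylcyclohex-2-en-1-one; 9β-methyl, 10β-arm | O=C1C=C(C)[C@](C)(CO[Si](C)(C)C(C)(C)C)[C@@H](CCCO[Si](C)(C)C(C)(C)C)C1 | intermediate
10 | lithium dienolate of 9 (C5=C6–OLi, C7=C8) | [Li]OC=1C=C(C)[C@](C)(CO[Si](C)(C)C(C)(C)C)[C@@H](CCCO[Si](C)(C)C(C)(C)C)C=1 | intermediate
11 | 5α-methyl enone | O=C1C=C(C)[C@](C)(CO[Si](C)(C)C(C)(C)C)[C@@H](CCCO[Si](C)(C)C(C)(C)C)[C@@H]1C | intermediate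
12 | lithium dienolate of 11 | [Li]OC=1C=C(C)[C@](C)(CO[Si](C)(C)C(C)(C)C)[C@@H](CCCO[Si](C)(C)C(C)(C)C)C=1C | intermediate
13 | 5α-(1-hydroxyethyl)-5β-methyl enone (carbinol epimers) | O=C1C=C(C)[C@](C)(CO[Si](C)(C)C(C)(C)C)[C@@H](CCCO[Si](C)(C)C(C)(C)C)[C@]1(C)C(C)O | intermediate
14 | 5α-acetyl-5β-methyl enone (1,3-diketone) | O=C1C=C(C)[C@](C)(CO[Si](C)(C)C(C)(C)C)[C@@H](CCCO[Si](C)(C)C(C)(C)C)[C@]1(C)C(C)=O | intermediate
15 | 7α,8α-dihydroxy diketone | O=C1[C@H](O)[C@](C)(O)[C@](C)(CO[Si](C)(C)C(C)(C)C)[C@@H](CCCO[Si](C)(C)C(C)(C)C)[C@]1(C)C(C)=O | intermediate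
16 | 6β,7α,8α-triol methyl ketone | O[C@H]1[C@H](O)[C@](C)(O)[C@](C)(CO[Si](C)(C)C(C)(C)C)[C@@H](CCCO[Si](C)(C)C(C)(C)C)[C@]1(C)C(C)=O | intermediate
17 | 6β,7α-diacetate, 8α-OH free, bis-TBS ether | CC(=O)O[C@H]1[C@H](OC(C)=O)[C@](C)(O)[C@](C)(CO[Si](C)(C)C(C)(C)C)[C@@H](CCCO[Si](C)(C)C(C)(C)C)[C@]1(C)C(C)=O | intermediate
18 | diacetate with free C3 and C11 primary alcohols | CC(=O)O[C@H]1[C@H](OC(C)=O)[C@](C)(O)[C@](C)(CO)[C@@H](CCCO)[C@]1(C)C(C)=O | intermediate
19 | diacetate dialdehyde (C3 and C11 formyl) | CC(=O)O[C@H]1[C@H](OC(C)=O)[C@](C)(O)[C@](C)(C=O)[C@@H](CCC=O)[C@]1(C)C(C)=O | intermediate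
20 | C11 aldehyde with C3=C(CH3)2 arm | CC(=O)O[C@H]1[C@H](OC(C)=O)[C@](C)(O)[C@](C)(C=O)[C@@H](CCC=C(C)C)[C@]1(C)C(C)=O | intermediate
21 | (E)-C11=C12 iodoalkene with C4 acetyl and C3=C(CH3)2 arm | CC(=O)O[C@H]1[C@H](OC(C)=O)[C@](C)(O)[C@](C)(/C=C/I)[C@@H](CCC=C(C)C)[C@]1(C)C(C)=O | intermediate
22 | oxetane from C4=O and C3=C(CH3)2 (ring A closed, C3–C4 single bond) | CC(=O)O[C@H]1[C@H](OC(C)=O)[C@](C)(O)[C@](C)(/C=C/I)[C@H]2CCC3C(C)(C)OC3(C)[C@]12C | intermediate
23 | 6β,7α-diacetoxy-8α-hydroxy-9α-[(E)-2-iodovinyl] trans-decalin with C3=C4 | CC(=O)O[C@H]1[C@H](OC(C)=O)[C@](C)(O)[C@](C)(/C=C/I)[C@H]2CCC=C(C)[C@]12C | intermediate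
24 | 4-bromofuran-2(5H)-one | BrC1=CC(=O)OC1 | starting material
25 | 4-(tributylstannyl)furan-2(5H)-one | CCCC[Sn](CCCC)(CCCC)C1=CC(=O)OC1 | intermediate
26 | CNP0383656.1 | CC(=O)O[C@H]1[C@H](OC(C)=O)[C@](C)(O)[C@](C)(/C=C/C2=CC(=O)OC2)[C@H]2CCC=C(C)[C@]12C | target

**Step count and risks**

Total steps: 19. Longest linear sequence: 17 steps (steps 1, 3–17 and 19, from 1 to 26).

Steps most likely to fail:

Step 17. The iron-bound ketone–olefin pair may leave the metathesis manifold: proton loss from the carbocationic intermediate (carbonyl-ene type) or sequestration of the catalyst by the tertiary hydroxyl and the acetates, so that the oxetane does not form or does not fragment. The fallback replaces carbonyl–olefin by olefin–olefin metathesis. Setting out from 21, the C4 ketone would be methylenated under Lombardo conditions (Zn, CH2Br2, TiCl4, THF–CH2Cl2, 0 °C, esters tolerated) to the 5α-isopropenyl compound F1. Ring A would then be closed by ring-closing olefin metathesis with the second-generation Grubbs catalyst RuCl2(=CHPh)(PCy3)(H2IMes) in toluene at 80 °C under ethene (ethenolysis of the prenyl terminus, then closure onto the isopropenyl group). This comes back to the route at 23.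

Step 3. The trisubstituted enal may be too unreactive toward the hindered catalyst, or facial discrimination may erode and give material of low enantiomeric purity. The fallback is a racemic cycloaddition followed by enzymatic resolution. From 3 and 5, a Diels–Alder reaction promoted by Me2AlCl (CH2Cl2, −78 → −20 °C) would give 6 together with its enantiomer, the ent-adduct F2. NaBH4 reduction would give 7 together with its enantiomer, the ent-alcohol F3. A lipase (vinyl acetate, tert-butyl methyl ether), chosen by screening to acylate the unwanted enantiomer, would convert F3 into the ent-acetate F4 and leave 7, which is separated by chromatography and re-enters the route at 7.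

Step 10. Osmylation of the hindered, electron-poor enone may be sluggish, with slow degradation of the 1,3-diketone (retro-Claisen cleavage) on long exposure to the aqueous oxidant. The fallback reduces first and osmylates an electron-rich olefin. From 14, Luche reduction (NaBH4, CeCl3·7H2O, MeOH, −78 °C) of the conjugated C6 carbonyl from the α face would give the 6β-allylic alcohol F5. Osmylation (OsO4, N-methylmorpholine N-oxide) of its now electron-rich C7=C8 bond, anti to the allylic hydroxyl and to the axial methyl groups, would give the triol 16 directly, where the route is rejoined.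

Further compounds

F1 | step 17 | 5α-isopropenyl analogue of 21 (C4 ketone methylenated) | CC(=O)O[C@H]1[C@H](OC(C)=O)[C@](C)(O)[C@](C)(/C=C/I)[C@@H](CCC=C(C)C)[C@]1(C)C(C)=C
F2 | step 3 | enantiomer of 6 (ent-adduct) | CC(C)[Si](C(C)C)(C(C)C)OC1=CC(C)[C@@](C)(C=O)[C@H](CCCO[Si](C)(C)C(C)(C)C)C1
F3 | step 3 | enantiomer of 7 (ent-alcohol) | CC(C)[Si](C(C)C)(C(C)C)OC1=CC(C)[C@@](C)(CO)[C@H](CCCO[Si](C)(C)C(C)(C)C)C1
F4 | step 3 | acetate of the ent-alcohol F3 | CC(C)[Si](C(C)C)(C(C)C)OC1=CC(C)[C@@](C)(COC(C)=O)[C@H](CCCO[Si](C)(C)C(C)(C)C)C1
F5 | step 10 | 6β-allylic alcohol from 14 (C7=C8, C4 ketone intact) | O[C@H]1C=C(C)[C@](C)(CO[Si](C)(C)C(C)(C)C)[C@@H](CCCO[Si](C)(C)C(C)(C)C)[C@]1(C)C(C)=O
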